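**Retrosynthetic overview**
1. Both CH2 bridges are cut last: the bis-Mannich base 21 of isobutyrylphloroglucinol (central ring) is joined to two molecules of isobutyrylfilicinic acid 17 through ortho-quinone methides.
2. 17 comes from dienone 13 by desilylation, oxidation and hydrolysis of two enol ethers, so no protecting group survives.
3. The six-membered ring of 13 is closed at its C1(=O)–C6(CH3)2 bond by 6π-electrocyclization of dienylketene 12. This ketene is released by strain-driven opening of a cyclobutenone assembled in the same flask from cyclobutenone 4 (dimethylketene + ethoxyacetylene) and ynol ether 9.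
4. Enabling feature: each outer ring is a 6,6-dimethylcyclohexa-2,4-dien-1-one whose quaternary C6 lies between the C1 carbonyl and oxygen-bearing C5, with oxygen also at C3. It cannot aromatize and is the valence isomer of a 3,5-dialkoxy dienylketene with a dimethyl-substituted terminus.
5. Ring order: four-membered ring of 4, transient four-membered ring of 11, then the carbocycle of 13 (made once, used twice); the aromatic central ring comes from phloroglucinol.

Key step: step 4

Assumption: the target has no stereocentre and no stereogenic double bond, so it is achiral and no enantioselective step is needed; it is drawn as one enol tautomer of an equilibrating set. Compounds 8, 9, 13 and 14 are racemates (11 a diastereomer mixture), and their carbinol centre is erased in step 6.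

**Step 1**
Reactants: 1 isobutyryl chloride; 2 ethoxyacetylene
Product: 4 3-ethoxy-4,4-dimethylcyclobut-2-en-1-one, via dimethylketene 3 (not isolated)
Conditions: Et3N (1.5 equiv), Et2O, 0 °C → reflux
Reagents that add atoms: none
Why: Et3N dehydrochlorinates 1 to dimethylketene, which undergoes a thermal ketene–alkyne [2+2] cycloaddition with the ynol ether in which the ketene carbonyl carbon bonds to the nucleophilic terminal alkyne carbon, so that OEt ends at C3 next to the CMe2 carbon.

**Step 2**
Reactants: 5 2-chloro-1,1-dimethoxyethane; 6 isobutyraldehyde
Product: 8 rac-1-methoxy-4-methylpent-1-yn-3-ol, via lithium methoxyacetylide 7 (not isolated)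
Conditions: LiNEt2 (3.1 equiv), THF, 0 °C; then 6, −78 → 0 °C; H2O quench
Reagents that add atoms: none
Why: Threefold action of the amide base (loss of methanol, loss of HCl, deprotonation) converts the chloroacetal into the lithium alkoxyacetylide, whose 1,2-addition to the aldehyde gives the propargylic alcohol; the carbinol centre forms without control and is erased in step 6.

**Step 3**
Reactants: 8 rac-1-methoxy-4-methylpent-1-yn-3-ol
Product: 9 rac-tert-butyl[(1-methoxy-4-methylpent-1-yn-3-yl)oxy]dimethylsilane
Conditions: TBSCl, imidazole, DMF, 0 °C → rt
Reagents that add atoms: tert-butyldimethylsilyl chloride, CC(C)(C)[Si](C)(C)Cl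
Why: Imidazole-promoted O-silylation of a secondary alcohol under basic conditions avoids the acid-triggered Meyer–Schuster rearrangement of the ynol ether carbinol and removes the OH that would trap ketenes in step 4.

**Step 4**
Reactants: 4 3-ethoxy-4,4-dimethylcyclobut-2-en-1-one (1.5 equiv); 9 rac-tert-butyl[(1-methoxy-4-methylpent-1-yn-3-yl)oxy]dimethylsilane
Product: 13 rac-2-[1-(tert-butyldimethylsilyloxy)-2-methylpropyl]-5-ethoxy-3-methoxy-6,6-dimethylcyclohexa-2,4-dien-1-one, via vinylketene 10 (not isolated), via alkenylcyclobutenone 11 (not isolated), via dienylketene 12 (not isolated)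
Conditions: PhMe, 130 °C, sealed tube
Reagents that add atoms: none
Why: Heating should open the strained ring of 4 by conrotatory 4π-electrocyclic cleavage of its C1–C4 bond to vinylketene 10, which adds to ynol ether 9 in a ketene–alkyne [2+2] cycloaddition (ketene carbonyl carbon to the alkyne carbon remote from OMe) to give 4-alkenylcyclobutenone 11; a second strain-releasing 4π opening gives dienylketene 12, whose 6π-electrocyclization joins the ketene carbon to the dimethyl-substituted enol ether terminus and so forms the C1(=O)–C6(CH3)2 bond of the carbocycle. The closest known reaction type is the Danheiser thermal annulation of cyclobutenones with alkoxyalkynes, together with the thermal recyclization of dienylketenes to 6,6-disubstituted cyclohexa-2,4-dienones; because C6 is quaternary the dienone cannot tautomerize to a phenol and is the product. The six-membered ring closes in the thermal disrotatory 6π-electrocyclic mode, and both four-membered rings are only transient. No new stereocentre is formed, since C6 carries two methyl groups and the racemic carbinol centre of 9 is carried through unchanged. The step needs regiocontrol in the [2+2] event, which the polarization of the ynol ether secures, and the geometry of 12 with the ketene carbon and C5 cis, which is reached because the dienylketene isomers interconvert through reversible reclosure to 11; a methyl ynol ether is chosen so that no retro-ene loss of an alkene can compete at this temperature, and 4 is used in excess to offset ketene dimerization.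

**Step 5**
Reactants: 13 rac-2-[1-(tert-butyldimethylsilyloxy)-2-methylpropyl]-5-ethoxy-3-methoxy-6,6-dimethylcyclohexa-2,4-dien-1-one
Product: 14 rac-5-ethoxy-2-(1-hydroxy-2-methylpropyl)-3-methoxy-6,6-dimethylcyclohexa-2,4-dien-1-one
Conditions: HF·pyridine, pyridine, THF, 0 °C → rt
Reagents that add atoms: none
Why: Fluoride cleaves the Si–O bond (silyl ether deprotection), and the pyridine buffer should keep the two acid-labile enol ethers intact.

**Step 6**
Reactants: 14 rac-5-ethoxy-2-(1-hydroxy-2-methylpropyl)-3-methoxy-6,6-dimethylcyclohexa-2,4-dien-1-one
Product: 15 5-ethoxy-3-methoxy-6,6-dimethyl-2-(2-methylpropanoyl)cyclohexa-2,4-dien-1-one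
Conditions: Dess–Martin periodinane, pyridine, CH2Cl2, 0 °C → rt
Reagents that add atoms: none
Why: Dess–Martin oxidation of the secondary alcohol installs the 2-methylpropanoyl group on C2 and removes the only stereocentre of the route; the hypervalent iodine reagent should not touch the enol ethers.

**Step 7**
Reactants: 15 5-ethoxy-3-methoxy-6,6-dimethyl-2-(2-methylpropanoyl)cyclohexa-2,4-dien-1-one
Product: 17 3,5-dihydroxy-6,6-dimethyl-2-(2-methylpropanoyl)cyclohexa-2,4-dien-1-one (isobutyrylfilicinic acid), via monoethyl ether 16 (not isolated)
Conditions: 2 M aq. HCl, THF, 50 °C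
Reagents that add atoms: water, O
Why: Acid-catalysed hydrolysis of the two vinylogous ester (enol ether) groups proceeds by conjugate addition of water and loss of alcohol, the doubly activated 3-methoxy group expected first; the acyl trione is stable to aqueous acid.

**Step 8**
Reactants: 18 phloroglucinol; 1 isobutyryl chloride
Product: 19 2-methyl-1-(2,4,6-trihydroxyphenyl)propan-1-one (isobutyrylphloroglucinol)
Conditions: AlCl3 (4 equiv), PhNO2, rt → 60 °C; ice/aq. HCl work-up
Reagents that add atoms: none
Why: Friedel–Crafts acylation of the electron-rich arene stops at monoacylation because the first acyl group deactivates the ring and is hydrogen-bonded to the flanking OH groups.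

**Step 9**
Reactants: 19 2-methyl-1-(2,4,6-trihydroxyphenyl)propan-1-one
Product: 21 1-{3,5-bis[(dimethylamino)methyl]-2,4,6-trihydroxyphenyl}-2-methylpropan-1-one, via mono-Mannich base 20 (not isolated)
Conditions: CH2(NMe2)2 (2.2 equiv), EtOH, 0 °C → rt
Reagents that add atoms: N,N,N',N'-tetramethylmethanediamine, CN(C)CN(C)C
Why: Double phenolic Mannich reaction, in which the acidic phenol protonates the aminal to the iminium ion that substitutes the two remaining activated ring positions; with both positions blocked the product cannot oligomerize through carbon.

**Step 10**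
Reactants: 21 1-{3,5-bis[(dimethylamino)methyl]-2,4,6-trihydroxyphenyl}-2-methylpropan-1-one; 17 isobutyrylfilicinic acid (2.2 equiv)
Product: 25 onind (target), via quinone methide 22 (not isolated), via monoadduct 23 (not isolated), via quinone methide 24 (not isolated)
Conditions: 1,4-dioxane, 90 °C, N2 sweep; dil. aq. HCl wash
Reagents that add atoms: none
Why: Proton transfer from the vinylogous acid 17 and thermal loss of dimethylamine generate an ortho-quinone methide on the central ring, which is captured by Michael addition of the only nucleophilic carbon of 17 (C4, between the two enolic carbons), and the sequence repeats at the second aminomethyl group (Mannich-base alkylation of a cyclic β-dicarbonyl compound).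

**Compound list**
1 | isobutyryl chloride | CC(C)C(=O)Cl | starting material
2 | ethoxyacetylene | CCOC#C | starting material
3 | dimethylketene | CC(C)=C=O | intermediate
4 | 3-ethoxy-4,4-dimethylcyclobut-2-en-1-one | CCOC1=CC(=O)C1(C)C | intermediate
5 | 2-chloro-1,1-dimethoxyethane | COC(CCl)OC | starting material
6 | isobutyraldehyde | CC(C)C=O | starting material
7 | lithium methoxyacetylide | [Li+].[C-]#COC | intermediate
8 | rac-1-methoxy-4-methylpent-1-yn-3-ol | COC#CC(O)C(C)C | intermediate
9 | rac-tert-butyl[(1-methoxy-4-methylpent-1-yn-3-yl)oxy]dimethylsilane | COC#CC(O[Si](C)(C)C(C)(C)C)C(C)C | intermediate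
10 | 3-ethoxy-4-methylpenta-1,3-dien-1-one (vinylketene) | CCOC(C=C=O)=C(C)C | intermediate
11 | 2-[1-(tert-butyldimethylsilyloxy)-2-methylpropyl]-4-(1-ethoxy-2-methylprop-1-enyl)-3-methoxycyclobut-2-en-1-one (diastereomer mixture) | CCOC(=C(C)C)C1C(OC)=C(C(O[Si](C)(C)C(C)(C)C)C(C)C)C1=O | intermediate
12 | (3E)-2-[1-(tert-butyldimethylsilyloxy)-2-methylpropyl]-5-ethoxy-3-methoxy-6-methylhepta-1,3,5-trien-1-one (dienylketene, racemic) | CCOC(=C(C)C)\C=C(OC)/C(=C=O)C(O[Si](C)(C)C(C)(C)C)C(C)C | intermediate
13 | rac-2-[1-(tert-butyldimethylsilyloxy)-2-methylpropyl]-5-ethoxy-3-methoxy-6,6-dimethylcyclohexa-2,4-dien-1-one | CCOC1=CC(OC)=C(C(O[Si](C)(C)C(C)(C)C)C(C)C)C(=O)C1(C)C | intermediate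
14 | rac-5-ethoxy-2-(1-hydroxy-2-methylpropyl)-3-methoxy-6,6-dimethylcyclohexa-2,4-dien-1-one | CCOC1=CC(OC)=C(C(O)C(C)C)C(=O)C1(C)C | intermediate
15 | 5-ethoxy-3-methoxy-6,6-dimethyl-2-(2-methylpropanoyl)cyclohexa-2,4-dien-1-one | CCOC1=CC(OC)=C(C(=O)C(C)C)C(=O)C1(C)C | intermediate
16 | 5-ethoxy-3-hydroxy-6,6-dimethyl-2-(2-methylpropanoyl)cyclohexa-2,4-dien-1-one | CCOC1=CC(O)=C(C(=O)C(C)C)C(=O)C1(C)C | intermediate
17 | 3,5-dihydroxy-6,6-dimethyl-2-(2-methylpropanoyl)cyclohexa-2,4-dien-1-one (isobutyrylfilicinic acid) | CC(C)C(=O)C1=C(O)C=C(O)C(C)(C)C1=O | intermediate
18 | phloroglucinol | Oc1cc(O)cc(O)c1 | starting material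
19 | 2-methyl-1-(2,4,6-trihydroxyphenyl)propan-1-one | CC(C)C(=O)c1c(O)cc(O)cc1O | intermediate
20 | 1-{3-[(dimethylamino)methyl]-2,4,6-trihydroxyphenyl}-2-methylpropan-1-one | CC(C)C(=O)c1c(O)cc(O)c(CN(C)C)c1O | intermediate
21 | 1-{3,5-bis[(dimethylamino)methyl]-2,4,6-trihydroxyphenyl}-2-methylpropan-1-one | CC(C)C(=O)c1c(O)c(CN(C)C)c(O)c(CN(C)C)c1O | intermediate
22 | 4-[(dimethylamino)methyl]-3,5-dihydroxy-6-methylidene-2-(2-methylpropanoyl)cyclohexa-2,4-dien-1-one | CC(C)C(=O)C1=C(O)C(CN(C)C)=C(O)C(=C)C1=O | intermediate
23 | mono-bridged aminomethyl intermediate (central ring carrying one filicinic unit and one CH2NMe2) | CC(C)C(=O)c1c(O)c(CN(C)C)c(O)c(CC2=C(O)C(C)(C)C(=O)C(C(=O)C(C)C)=C2O)c1O | intermediate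
24 | second quinone methide (central ring carrying one filicinic unit and one exocyclic CH2) | CC(C)C(=O)C1=C(O)C(CC2=C(O)C(C)(C)C(=O)C(C(=O)C(C)C)=C2O)=C(O)C(=C)C1=O | intermediate
25 | onind | CC(C)C(=O)C1=C(O)C(Cc2c(O)c(CC3=C(O)C(C)(C)C(=O)C(C(=O)C(C)C)=C3O)c(O)c(C(=O)C(C)C)c2O)=C(O)C(C)(C)C1=O | target

**Step count and risks**
Total step count: 10. Longest linear sequence: 7 steps (2, 3, 4, 5, 6, 7, 10).

Steps most likely to fail:

1. Step 4. The first ring opening must turn one C4 methyl group inward, so it may need a temperature at which vinylketene 10 is drained by a 1,5-hydrogen shift or by dimerization before the hindered alkyne 9 captures it. Fallback: the outer ring is then made by dearomatization instead of ring construction. It sets out from 19, whose double C-methylation at one ring carbon with iodomethane and sodium methoxide in methanol (the known entry to acylfilicinic acids) should give 17 directly; there it comes back to the route before step 10. No new compound is involved.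

2. Step 10. Released dimethylamine can re-add, and the methylene bridges can exchange by retro-Michael/Michael steps, which would scramble the trimer into symmetrical dimers; O-alkylation of the quinone methide may also compete. Fallback with reversed polarity: it sets out from 17, which with N,N,N',N'-tetramethylmethanediamine in EtOH should give the Mannich base 4-[(dimethylamino)methyl]-3,5-dihydroxy-6,6-dimethyl-2-(2-methylpropanoyl)cyclohexa-2,4-dien-1-one F1. Warming two equivalents of F1 with 19 in dioxane should let the two free positions of the arene add in turn to the acceptor formed by amine loss, and the sequence comes back at 25.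

3. Step 9. The mono-Mannich base 20 may lose amine before the second aminomethylation and alkylate unreacted 19, which would lead to methylene-linked oligomers of the central ring. Fallback without any aminomethyl compound: it sets out from 19, which is condensed directly with two equivalents each of 17 and aqueous formaldehyde in dilute aqueous NaOH at room temperature and then acidified (the classical formaldehyde condensation to methylene-bis phloroglucinols), and comes back at 25. No new compound is isolated.

**Further compounds**
F0 | step 4 | none | none
F1 | step 10 | 4-[(dimethylamino)methyl]-3,5-dihydroxy-6,6-dimethyl-2-(2-methylpropanoyl)cyclohexa-2,4-dien-1-one | CC(C)C(=O)C1=C(O)C(CN(C)C)=C(O)C(C)(C)C1=O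
F0 | step 9 | none | none
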